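**Plan**

1. Locants (spiro[5.5]undecane, kept throughout): ring A = C1(Me)=C2H–C3H(OH)–C4HBr–C5Me2–C6; ring B = C6–C7H2–C8(Br)=C9(Me)–C10H2–C11H2.
2. Retrosynthesis: C8–Br/C8=C9 go back to a C8 ketone, and this to a C7=C8 alkene. The trans C3–O/C4–Br pair goes back to a C1=C2–C3=C4 diene. Both π-systems come from the C3 and C7 carbonyl groups of a spiro enedione, which is cut at C4–C5 and C6–C1.
3. Enabling feature: C4, C3, C2, C1 and the C1 methyl are the five carbons of pent-3-yn-2-one. Ring B with C5 and its two methyls is a p-menthane in which C7, C6 and C5 are the carbonyl, α- and β-carbons of the exocyclic enone of pulegone.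
4. Forward: ring B is bought. Ring A closes in one flask (C4–C5 by Mukaiyama–Michael addition, C6–C1 by 6-endo-dig Michael addition). The remaining seven steps only change functional groups.
5. Stereochemistry: the C9 methyl of (S)-pulegone directs the axial closure at C6 and is flattened when C8=C9 is made. C4 and C3 come from face-selective anti bromoacetoxylation of the diene under control of C6.

Key step: step 2

Remark: the C8 configuration after hydroboration (C–B, then C–OH) is drawn for borane attack anti to the C9 methyl; it has no bearing on the route because C8 becomes a ketone one step later.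

**Step 1**
Reactants: 1 pent-3-yn-2-one
Product: 2 2-(trimethylsilyloxy)pent-1-en-3-yne
Conditions: TMSOTf, Et3N, Et2O, 0 °C
Reagents that add atoms: trimethylsilyl trifluoromethanesulfonate, C[Si](C)(C)OS(=O)(=O)C(F)(F)F
Why: Soft enolisation–O-silylation of a methyl ketone: the silyl triflate activates the carbonyl, the amine removes a proton from the acetyl CH3, the only α-position, and the cross-conjugated silyl enol ether should form with the alkyne untouched.

**Step 2**
Reactants: 3 (S)-(−)-pulegone; 2 2-(trimethylsilyloxy)pent-1-en-3-yne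
Product: 6 (6R,9S)-1,5,5,9-tetramethylspiro[5.5]undec-1-ene-3,7-dione, via trichlorotitanium enolate 4 (not isolated), via C2-titanated enedione 5 (not isolated)
Conditions: TiCl4 (2.2 equiv), CH2Cl2, −78 °C, slow addition of 2; −78 → 0 °C; H2O
Reagents that add atoms: none
Why: Proposed new method: TiCl4 binds the s-cis enone of 3, the CH2 terminus of 2 adds to the isopropylidene carbon (C4–C5 bond, silyl group lost) and leaves the regiodefined tetrasubstituted titanium enolate 4; on warming its α-carbon adds to the methyl-bearing alkyne carbon of the Ti-activated ynone (C6–C1 bond), and the in-plane vinyl–metal species 5, which cannot relax to a linear allenolate inside a six-membered ring and is therefore the costly point of the sequence, is protonated at C2 on quench. The closest known reaction types are the Mukaiyama–Michael addition of silyl enol ethers to β,β-disubstituted enones, the 6-endo-dig Michael closure of tethered enolates onto ynones and the Lewis-acid double Michael annulation of 2-silyloxydienes with enones; new is their union in one flask with an enyne donor and an unstabilised ketone enolate. Ring A closes 6-endo-dig by anti addition across the alkyne, both alkyne carbons becoming ring members. C6 is the only new stereocentre and is controlled by the C9 methyl group: the half-chair enolate with this methyl equatorial is attacked along the axial, chair-forming trajectory, so the C6–C1 bond ends axial and cis to the methyl and the CMe2 arm equatorial (6R). The step needs 1,4- over 1,2-addition to 3 (hindered carbonyl, fixed s-cis geometry, soft donor), addition of 2 to 3 rather than to ynone already formed (pre-complexed 3, slow addition of 2) and β-carbon closure through the enolate carbon (O-attack or attack at the ynone carbonyl would need eight- and four-membered rings). The C6 epimer is a diastereomer as long as C9 is stereogenic and is removed here by chromatography, which protects the enantiopurity of the final product.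

**Step 3**
Reactants: 6 (6R,9S)-1,5,5,9-tetramethylspiro[5.5]undec-1-ene-3,7-dione
Product: 8 (6S,9S)-1,5,5,9-tetramethylspiro[5.5]undeca-1,3,7-triene-3,7-diyl bis(trifluoromethanesulfonate), via dilithium bis-enolate 7 (not isolated)
Conditions: LDA (2.5 equiv), THF, −78 °C (6 added to the base); N-(5-chloro-2-pyridyl)triflimide (2.5 equiv), −78 → 0 °C
Reagents that add atoms: N-(5-chloropyridin-2-yl)bis(trifluoromethanesulfonyl)imide, FC(F)(F)S(=O)(=O)N(c1ccc(Cl)cn1)S(=O)(=O)C(F)(F)F
Why: Kinetic enolate formation and O-triflation: the amide base removes the α′-proton at C4 of the enone (cross-conjugated dienolate, as with other 3,5,5-trisubstituted cyclohexenones) and a proton at C8, the only α-position of the ring-B ketone because C6 is quaternary, and the pyridyl triflimide traps both oxygens without touching C6 or C9.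

**Step 4**
Reactants: 8 the bis(enol triflate)
Product: 9 (6S,9S)-1,5,5,9-tetramethylspiro[5.5]undeca-1,3,7-triene
Conditions: Pd(OAc)2 (cat.), PPh3, HCO2H, Bu3N, DMF, 60 °C
Reagents that add atoms: none
Why: Palladium-catalysed formate reduction of enol triflates (oxidative addition, decarboxylation of formate, C–H reductive elimination) exchanges each OTf for H and leaves the double bonds where the enolates had them, while quaternary C5 and C6 rule out migration of the ring-A diene.

**Step 5**
Reactants: 9 the triene
Product: 10 (3S,4S,6S,9S)-4-bromo-1,5,5,9-tetramethylspiro[5.5]undeca-1,7-dien-3-yl acetate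
Conditions: NBS (1.0 equiv), AcOH, NaOAc, CH2Cl2, −20 → 0 °C, dark
Reagents that add atoms: N-bromosuccinimide, O=C1CCC(=O)N1Br; acetic acid, CC(=O)O
Why: Electrophilic anti bromoacetoxylation (cohalogenation) of the most nucleophilic π-system: Br+ adds to the diene terminus C4 because the charge is then shared by C3 and the methyl-bearing C1, acetate opens the bromonium ion at C3 from the opposite face (capture at C1 would put three fully substituted carbons in a row and should be reversible in AcOH), which fixes the 3,4-trans relation, and Br+ is expected on the ring-A face that carries the flat vinylic C7–H rather than C11H2, which gives 3S,4S.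

**Step 6**
Reactants: 10 the bromoacetate
Product: 12 (3S,4S,6S,8S,9S)-4-bromo-8-hydroxy-1,5,5,9-tetramethylspiro[5.5]undec-1-en-3-yl acetate, via C8 alkylborane 11 (not isolated)
Conditions: BH3·THF (1.2 equiv), THF, 0 °C → rt; 30% H2O2, pH 7 phosphate buffer, MeOH, 0 °C
Reagents that add atoms: hydrogen peroxide, OO
Why: Hydroboration–oxidation: borane adds syn to the cis-disubstituted C7=C8 alkene with boron on C8, away from quaternary C6 and anti to the pseudoaxial C6–C1 bond and the C9 methyl, whereas the trisubstituted C1=C2 alkene wedged between C6 and the C3 acetate, the ester and the neopentyl bromide should react far more slowly, and the buffered oxidation spares the acetate.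

**Step 7**
Reactants: 12 the C8 alcohol
Product: 13 (3S,4S,6S,9S)-4-bromo-1,5,5,9-tetramethyl-8-oxospiro[5.5]undec-1-en-3-yl acetate
Conditions: DMP, CH2Cl2, rt
Reagents that add atoms: none
Why: Dess–Martin oxidation of a secondary alcohol under near-neutral conditions completes the 1,2-transposition of the ring-B carbonyl from C7 to C8 and leaves the allylic acetate, the secondary bromide and the alkene alone.

**Step 8**
Reactants: 13 the C8 ketone
Product: 14 (3S,4S,6S)-4,8-dibromo-1,5,5,9-tetramethylspiro[5.5]undeca-1,8-dien-3-yl acetate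
Conditions: (PhO)3P, Br2, CH2Cl2, −60 °C; Et3N, 13; → rt, then reflux
Reagents that add atoms: bromine (delivered as the phosphite–bromine adduct), BrBr
Why: Deoxygenative bromination of an enolisable ketone with the triphenyl phosphite–bromine reagent (O-phosphonium activation, bromide addition, amine-induced loss of phosphate) gives the vinyl bromide, and the proton should leave from C9 rather than from neopentyl C7 because this gives the tetrasubstituted alkene and C7–H is shielded by C6; bromine is bound to phosphorus before 13 is added, so C1=C2 is not exposed to it, and the C9 stereocentre disappears here.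

**Step 9**
Reactants: 14 the dibromo acetate
Product: 15 (3S,4S,6S)-4,8-dibromo-1,5,5,9-tetramethylspiro[5.5]undeca-1,8-dien-3-ol (target)
Conditions: DIBAL-H (2.5 equiv), CH2Cl2, −78 °C; aq. Rochelle salt
Reagents that add atoms: none
Why: Reductive ester cleavage with DIBAL-H breaks the acyl C–O bond only, so C3 keeps its configuration, and the low temperature and absence of a free basic alkoxide avoid epoxide closure onto the trans C4 bromide, while the vinyl and neopentyl bromides are inert.

**Compound list**

1 | pent-3-yn-2-one | CC#CC(C)=O | starting material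
2 | 2-(trimethylsilyloxy)pent-1-en-3-yne | C=C(O[Si](C)(C)C)C#CC | intermediate
3 | (S)-(−)-pulegone, (5S)-5-methyl-2-(propan-2-ylidene)cyclohexan-1-one | C[C@H]1CCC(=C(C)C)C(=O)C1 | starting material
4 | trichlorotitanium enolate (ring C=C–OTi) of (5S)-5-methyl-2-(2-methyl-4-oxohept-5-yn-2-yl)cyclohexanone, not isolated | C[C@H]1CCC(=C(O[Ti](Cl)(Cl)Cl)C1)C(C)(C)CC(=O)C#CC | intermediate
5 | ring-closed enedione bearing TiCl3 on C2, not isolated | CC1=C([Ti](Cl)(Cl)Cl)C(=O)CC(C)(C)[C@]12CC[C@H](C)CC2=O | intermediate
6 | (6R,9S)-1,5,5,9-tetramethylspiro[5.5]undec-1-ene-3,7-dione (C6–C1 bond cis to the C9 methyl) | CC1=CC(=O)CC(C)(C)[C@]12CC[C@H](C)CC2=O | intermediate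
7 | dilithium bis-enolate of 6 (C3–OLi/C3=C4 and C7–OLi/C7=C8), not isolated | CC1=CC(O[Li])=CC(C)(C)[C@]12CC[C@H](C)C=C2O[Li] | intermediate
8 | (6S,9S)-1,5,5,9-tetramethylspiro[5.5]undeca-1,3,7-triene-3,7-diyl bis(trifluoromethanesulfonate) | CC1=CC(OS(=O)(=O)C(F)(F)F)=CC(C)(C)[C@]12CC[C@H](C)C=C2OS(=O)(=O)C(F)(F)F | intermediate
9 | (6S,9S)-1,5,5,9-tetramethylspiro[5.5]undeca-1,3,7-triene | CC1=CC=CC(C)(C)[C@]12CC[C@H](C)C=C2 | intermediate
10 | (3S,4S,6S,9S)-4-bromo-1,5,5,9-tetramethylspiro[5.5]undeca-1,7-dien-3-yl acetate (Br cis to C7, OAc trans to Br) | CC1=C[C@H](OC(C)=O)[C@@H](Br)C(C)(C)[C@]12CC[C@H](C)C=C2 | intermediate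
11 | C8 alkylborane (BH2 on C8, trans to the C9 methyl), not isolated | CC1=C[C@H](OC(C)=O)[C@@H](Br)C(C)(C)[C@]12CC[C@H](C)[C@@H](B)C2 | intermediate
12 | (3S,4S,6S,8S,9S)-4-bromo-8-hydroxy-1,5,5,9-tetramethylspiro[5.5]undec-1-en-3-yl acetate | CC1=C[C@H](OC(C)=O)[C@@H](Br)C(C)(C)[C@]12CC[C@H](C)[C@@H](O)C2 | intermediate
13 | (3S,4S,6S,9S)-4-bromo-1,5,5,9-tetramethyl-8-oxospiro[5.5]undec-1-en-3-yl acetate | CC1=C[C@H](OC(C)=O)[C@@H](Br)C(C)(C)[C@]12CC[C@H](C)C(=O)C2 | intermediate
14 | (3S,4S,6S)-4,8-dibromo-1,5,5,9-tetramethylspiro[5.5]undeca-1,8-dien-3-yl acetate | CC1=C[C@H](OC(C)=O)[C@@H](Br)C(C)(C)[C@]12CCC(C)=C(Br)C2 | intermediate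
15 | (3S,4S,6S)-4,8-dibromo-1,5,5,9-tetramethylspiro[5.5]undeca-1,8-dien-3-ol | CC1=C[C@H](O)[C@@H](Br)C(C)(C)[C@]12CCC(C)=C(Br)C2 | target

**Totals**

Total step count: 9. Longest linear sequence: 9 steps (from 1; 8 from 3).

**Steps most likely to fail**

**Step 2 (the labelled step).**
- Risk: after the first C–C bond the titanium enolate may fail to add to the alkyne, because the closure passes through an unstabilised in-plane vinyl anion equivalent. The sequence then stalls at the open chain, chloride adds to the ynone, or the silyl enol ether is used up by oligomerisation. Face selection at C6 may also be only moderate.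
- Fallback, from 3 and 2 back to 6, by known reactions only: the Mukaiyama–Michael addition is run alone (TiCl4, 1.1 equiv, CH2Cl2, −78 °C, aqueous quench). After equilibration of the α-centre it gives the trans-diketone (2R,5S)-5-methyl-2-(2-methyl-4-oxohept-5-yn-2-yl)cyclohexan-1-one F1. Hydrochlorination of the ynone with LiCl in AcOH turns the sp acceptor into the β-chlorovinyl ketone (2R,5S)-2-[(5Z)-6-chloro-2-methyl-4-oxohept-5-en-2-yl]-5-methylcyclohexan-1-one F2. t-BuOK in t-BuOH/THF then enolises reversibly, and only the tertiary α-carbon can reach the β-carbon through a six-membered transition state. A 6-endo-trig addition followed by loss of chloride therefore gives 6 by way of an ordinary conjugated enolate. Any ynone or allenone regenerated by loss of HCl is an acceptor at the same carbon. The C9 methyl selects the face as before, and the C6 epimers are separated at 6.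

**Step 5.**
- Risk: poor facial selectivity in the delivery of Br+ (the two faces of ring A differ only in C7 versus C11), capture of the allyl cation at C1, or competing attack on the C7=C8 alkene.
- Fallback, from 9 back to 10, which moves control of C4 from a kinetic π-face choice to an equilibrium and sets C3 by hydride delivery and inversion:
  - NBS in aqueous acetone converts 9 into the two trans-bromohydrins, (3S,4S,6S,9S)-4-bromo-1,5,5,9-tetramethylspiro[5.5]undeca-1,7-dien-3-ol F3 and (3R,4R,6S,9S)-4-bromo-1,5,5,9-tetramethylspiro[5.5]undeca-1,7-dien-3-ol F4, whatever their proportion.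
  - DMP oxidises them to (4S,6S,9S)-4-bromo-1,5,5,9-tetramethylspiro[5.5]undeca-1,7-dien-3-one F5 and (4R,6S,9S)-4-bromo-1,5,5,9-tetramethylspiro[5.5]undeca-1,7-dien-3-one F6.
  - These differ only at the enolisable C4 and are equilibrated with catalytic HBr in AcOH towards the equatorial bromide, expected to be the former. The epimers are separable and the unwanted one can be resubmitted.
  - DIBAL-H should attack the carbonyl opposite to the pseudoaxial C5 methyl and give the cis-bromohydrin (3R,4S,6S,9S)-4-bromo-1,5,5,9-tetramethylspiro[5.5]undeca-1,7-dien-3-ol F7.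
  - A Mitsunobu reaction with AcOH (PPh3, DIAD) inverts C3 and gives 10.

**Step 8.**
- Risk: loss of the proton from C7 instead of C9 (wrong alkene position), arrest at a gem-dibromide, or ionisation of the allylic acetate by the bromophosphonium reagent.
- Fallback, from 13 back to 14, in which the alkene position is fixed first under equilibrating conditions and the C–Br bond is made by halodemetalation:
  - TMSOTf/Et3N under equilibrating conditions gives the more substituted silyl enol ether (3S,4S,6S)-4-bromo-1,5,5,9-tetramethyl-8-(trimethylsilyloxy)spiro[5.5]undeca-1,8-dien-3-yl acetate F8.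
  - CsF and PhNTf2 in DME exchange silicon for triflyl without moving the double bond and give (3S,4S,6S)-4-bromo-1,5,5,9-tetramethyl-8-(trifluoromethanesulfonyloxy)spiro[5.5]undeca-1,8-dien-3-yl acetate F9.
  - (Me3Sn)2, Pd(PPh3)4 and LiCl in THF give (3S,4S,6S)-4-bromo-1,5,5,9-tetramethyl-8-(trimethylstannyl)spiro[5.5]undeca-1,8-dien-3-yl acetate F10. The enol triflate should undergo oxidative addition well before the hindered allylic acetate.
  - NBS at low temperature replaces tin by bromine at the same carbon and gives 14.

**Further compounds**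

F1 | step 2 | (2R,5S)-5-methyl-2-(2-methyl-4-oxohept-5-yn-2-yl)cyclohexan-1-one | C[C@H]1CC[C@H](C(C)(C)CC(=O)C#CC)C(=O)C1
F2 | step 2 | (2R,5S)-2-[(5Z)-6-chloro-2-methyl-4-oxohept-5-en-2-yl]-5-methylcyclohexan-1-one | C[C@H]1CC[C@H](C(C)(C)CC(=O)/C=C(/C)Cl)C(=O)C1
F3 | step 5 | (3S,4S,6S,9S)-4-bromo-1,5,5,9-tetramethylspiro[5.5]undeca-1,7-dien-3-ol | CC1=C[C@H](O)[C@@H](Br)C(C)(C)[C@]12CC[C@H](C)C=C2
F4 | step 5 | (3R,4R,6S,9S)-4-bromo-1,5,5,9-tetramethylspiro[5.5]undeca-1,7-dien-3-ol | CC1=C[C@@H](O)[C@H](Br)C(C)(C)[C@]12CC[C@H](C)C=C2
F5 | step 5 | (4S,6S,9S)-4-bromo-1,5,5,9-tetramethylspiro[5.5]undeca-1,7-dien-3-one | CC1=CC(=O)[C@@H](Br)C(C)(C)[C@]12CC[C@H](C)C=C2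
F6 | step 5 | (4R,6S,9S)-4-bromo-1,5,5,9-tetramethylspiro[5.5]undeca-1,7-dien-3-one | CC1=CC(=O)[C@H](Br)C(C)(C)[C@]12CC[C@H](C)C=C2
F7 | step 5 | (3R,4S,6S,9S)-4-bromo-1,5,5,9-tetramethylspiro[5.5]undeca-1,7-dien-3-ol | CC1=C[C@@H](O)[C@@H](Br)C(C)(C)[C@]12CC[C@H](C)C=C2
F8 | step 8 | (3S,4S,6S)-4-bromo-1,5,5,9-tetramethyl-8-(trimethylsilyloxy)spiro[5.5]undeca-1,8-dien-3-yl acetate | CC1=C[C@H](OC(C)=O)[C@@H](Br)C(C)(C)[C@]12CCC(C)=C(O[Si](C)(C)C)C2
F9 | step 8 | (3S,4S,6S)-4-bromo-1,5,5,9-tetramethyl-8-(trifluoromethanesulfonyloxy)spiro[5.5]undeca-1,8-dien-3-yl acetate | CC1=C[C@H](OC(C)=O)[C@@H](Br)C(C)(C)[C@]12CCC(C)=C(OS(=O)(=O)C(F)(F)F)C2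
F10 | step 8 | (3S,4S,6S)-4-bromo-1,5,5,9-tetramethyl-8-(trimethylstannyl)spiro[5.5]undeca-1,8-dien-3-yl acetate | CC1=C[C@H](OC(C)=O)[C@@H](Br)C(C)(C)[C@]12CCC(C)=C([Sn](C)(C)C)C2
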